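The plan builds ring A of unit 2 (the flavone linked through C8) from scratch on C6 of a finished unit 1 (the 7-methoxy flavone), so no hindered biaryl coupling is needed. That ring carries oxygen at C5, C7 and C8a, the axis at C8 and the acyl carbon at C4a. This pattern is the sum of a ketene-acetal diene (C8a–C8–C7–C6) and a push–pull ynone (C5–C4a). One cycloaddition–aromatisation forms C5–C6 and C4a–C8a, closes the ring and leaves a single phenol (C8a) beside the acetyl group. Its precursor is the 1-methoxy-1,3-bis(trimethylsiloxy)diene of a 2-aryl acetoacetate whose aryl group is unit 1.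

Key step: step 13

Assumption: the SMILES defines no configuration for the C6–C8 biaryl axis, so the target is made as the racemic mixture of atropisomers and no step has to control the axis.

Step 1
Reactants: 1 1-(2,6-dihydroxy-4-methoxyphenyl)ethanone; 2 4-(benzyloxy)benzaldehyde
Product: 3 (E)-3-[4-(benzyloxy)phenyl]-1-(2,6-dihydroxy-4-methoxyphenyl)prop-2-en-1-one
Conditions: KOH (50% aq.), EtOH, rt; then 1 M HCl, 0 °C
Reagents that add atoms: none
Why: Claisen–Schmidt condensation of a methyl ketone with a non-enolisable aldehyde, in which the E geometry of the enone is the thermodynamic outcome of the base-induced loss of water.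

Step 2
Reactants: 3 (E)-3-[4-(benzyloxy)phenyl]-1-(2,6-dihydroxy-4-methoxyphenyl)prop-2-en-1-one
Product: 4 2-[4-(benzyloxy)phenyl]-5-hydroxy-7-methoxy-4H-chromen-4-one
Conditions: I2 (10 mol%), DMSO, 130 °C
Reagents that add atoms: none
Why: Iodine-catalysed oxidative cyclisation of a 2'-hydroxychalcone with DMSO as terminal oxidant; the two ortho phenols of 3 are equivalent, so only one flavone can form and the unused phenol stays as the chelated 5-OH.

Step 3
Reactants: 4 2-[4-(benzyloxy)phenyl]-5-hydroxy-7-methoxy-4H-chromen-4-one; 5 allyl bromide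
Product: 6 5-(allyloxy)-2-[4-(benzyloxy)phenyl]-7-methoxy-4H-chromen-4-one
Conditions: K2CO3, DMF, 60 °C
Reagents that add atoms: none
Why: Williamson ether synthesis; 4 has a single hydroxyl group, and carbonate in warm DMF should break its hydrogen bond to the C4 carbonyl and let it attack the reactive allylic bromide.

Step 4
Reactants: 6 5-(allyloxy)-2-[4-(benzyloxy)phenyl]-7-methoxy-4H-chromen-4-one
Product: 7 6-allyl-2-[4-(benzyloxy)phenyl]-5-hydroxy-7-methoxy-4H-chromen-4-one
Conditions: PhNEt2, 200 °C, argon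
Reagents that add atoms: none
Why: Aromatic Claisen rearrangement; the [3,3] shift from O5 can deliver the allyl group only to C6, because the other ortho position is the ring-fusion carbon C4a, and the chelated phenol is regenerated.

Step 5
Reactants: 7 6-allyl-2-[4-(benzyloxy)phenyl]-5-hydroxy-7-methoxy-4H-chromen-4-one
Product: 8 6-allyl-5-(benzyloxy)-2-[4-(benzyloxy)phenyl]-7-methoxy-4H-chromen-4-one
Conditions: BnBr, K2CO3, n-Bu4NI (cat.), DMF, 70 °C
Reagents that add atoms: benzyl bromide, BrCc1ccccc1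
Why: Williamson ether synthesis with iodide catalysis; capping O5 prevents hemiacetal and lactone formation with the C6 side chain in the coming oxidations and removes the only acidic proton before the enolate steps.

Step 6
Reactants: 8 6-allyl-5-(benzyloxy)-2-[4-(benzyloxy)phenyl]-7-methoxy-4H-chromen-4-one
Product: 10 2-{5-(benzyloxy)-2-[4-(benzyloxy)phenyl]-7-methoxy-4-oxo-4H-chromen-6-yl}acetaldehyde, via racemic 1,2-diol 9 (not isolated)
Conditions: OsO4 (2 mol%), NaIO4, 2,6-lutidine, dioxane/H2O, rt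
Reagents that add atoms: sodium periodate, [Na+].[O-]I(=O)(=O)=O (source of the aldehyde oxygen, passed on through OsO4)
Why: Lemieux–Johnson oxidative cleavage; OsO4 should dihydroxylate the isolated monosubstituted alkene far faster than the electron-poor trisubstituted C2=C3 bond of the pyrone, and periodate cleaves diol 9 and reoxidises osmium.

Step 7
Reactants: 10 2-{5-(benzyloxy)-2-[4-(benzyloxy)phenyl]-7-methoxy-4-oxo-4H-chromen-6-yl}acetaldehyde
Product: 11 2-{5-(benzyloxy)-2-[4-(benzyloxy)phenyl]-7-methoxy-4-oxo-4H-chromen-6-yl}acetic acid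
Conditions: NaClO2, NaH2PO4, 2-methyl-2-butene, t-BuOH/THF/H2O, 0 °C → rt
Reagents that add atoms: sodium chlorite, [Na+].[O-]Cl=O
Why: Pinnick oxidation; chlorous acid converts the aldehyde into the acid without a migration pathway and without touching ethers or pyrone, while excess 2-methyl-2-butene traps HOCl before it can chlorinate C8 of the electron-rich ring A.

Step 8
Reactants: 11 2-{5-(benzyloxy)-2-[4-(benzyloxy)phenyl]-7-methoxy-4-oxo-4H-chromen-6-yl}acetic acid
Product: 12 methyl 2-{5-(benzyloxy)-2-[4-(benzyloxy)phenyl]-7-methoxy-4-oxo-4H-chromen-6-yl}acetate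
Conditions: MeI, K2CO3, DMF, rt
Reagents that add atoms: iodomethane, CI
Why: SN2 esterification by carboxylate O-alkylation, under conditions too weakly basic to enolise the product or open the pyrone.

Step 9
Reactants: 12 methyl 2-{5-(benzyloxy)-2-[4-(benzyloxy)phenyl]-7-methoxy-4-oxo-4H-chromen-6-yl}acetate
Product: 14 methyl 2-{5-(benzyloxy)-2-[4-(benzyloxy)phenyl]-7-methoxy-4-oxo-4H-chromen-6-yl}-3-oxobutanoate, via lithium ester enolate 13 (not isolated)
Conditions: LiN(SiMe3)2 (2.1 equiv), THF, −78 °C; AcCl (1.05 equiv), −78 → −40 °C; AcOH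
Reagents that add atoms: acetyl chloride, CC(=O)Cl
Why: Crossed Claisen-type C-acylation of an ester enolate; LiN(SiMe3)2 is strong enough for the arylacetate but too weak and too bulky to metalate or add to the pyrone, and its second equivalent takes up the more acidic product so that enolate 13 is used up fully (the new stereocentre is labile and is erased in step 10).

Step 10
Reactants: 14 methyl 2-{5-(benzyloxy)-2-[4-(benzyloxy)phenyl]-7-methoxy-4-oxo-4H-chromen-6-yl}-3-oxobutanoate
Product: 15 methyl (Z)-2-{5-(benzyloxy)-2-[4-(benzyloxy)phenyl]-7-methoxy-4-oxo-4H-chromen-6-yl}-3-(trimethylsilyloxy)but-2-enoate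
Conditions: Me3SiCl, Et3N, toluene, rt; filtration under argon
Reagents that add atoms: chlorotrimethylsilane, C[Si](C)(C)Cl
Why: Silyl enol ether formation by O-silylation of a strongly enolised 2-aryl keto ester; the drawn geometry follows the chelated enol and does not matter, since either isomer leads to the same dienolate.

Step 11
Reactants: 15 methyl (Z)-2-{5-(benzyloxy)-2-[4-(benzyloxy)phenyl]-7-methoxy-4-oxo-4H-chromen-6-yl}-3-(trimethylsilyloxy)but-2-enoate
Product: 17 5-(benzyloxy)-2-[4-(benzyloxy)phenyl]-7-methoxy-6-[(1E)-1-methoxy-1,3-bis(trimethylsilyloxy)buta-1,3-dien-2-yl]-4H-chromen-4-one, via lithium dienolate 16 (not isolated)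
Conditions: LiN(i-Pr)2 (1.05 equiv), THF, −78 °C, 1 h; Me3SiCl, −78 → 0 °C; toluene, filtration under argon, used crude at once
Reagents that add atoms: chlorotrimethylsilane, C[Si](C)(C)Cl
Why: Gamma-deprotonation of a 3-siloxy enoate and O-silylation of dienolate 16, the usual second stage in making 1-alkoxy-1,3-bis(silyloxy)dienes; only a slight excess of base is used and the anion is aged before Me3SiCl is added, so that any kinetic metalation at C3 of the pyrone is corrected by proton transfer to the far better stabilised dienolate (the ketene-acetal geometry is uncontrolled and irrelevant).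

Step 12
Reactants: 18 ethoxyacetylene
Product: 21 4-ethoxybut-3-yn-2-one, via lithium ethoxyacetylide 19 (not isolated), via lithium hemiaminal adduct 20 (not isolated)
Conditions: n-BuLi, THF, −78 °C; MeC(O)N(OMe)Me, −78 → −30 °C; AcOH, −78 °C; cold Et2O/H2O extraction, kept below 30 °C
Reagents that add atoms: N-methoxy-N-methylacetamide, CON(C)C(C)=O
Why: Weinreb ketone synthesis with a lithium alkoxyacetylide; chelated adduct 20 holds until the cold buffered quench, which rules out double addition and limits both conjugate addition of the released amine and hydration of the ynol ether.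

Step 13
Reactants: 17 5-(benzyloxy)-2-[4-(benzyloxy)phenyl]-7-methoxy-6-[(1E)-1-methoxy-1,3-bis(trimethylsilyloxy)buta-1,3-dien-2-yl]-4H-chromen-4-one; 21 4-ethoxybut-3-yn-2-one
Product: 24 6-(3-acetyl-4-ethoxy-2,6-dihydroxyphenyl)-5-(benzyloxy)-2-[4-(benzyloxy)phenyl]-7-methoxy-4H-chromen-4-one, via cyclohexadiene cycloadduct 22 (not isolated), via bis(trimethylsilyl) ether 23 (not isolated)
Conditions: 21 (3 equiv), toluene, 75 °C, sealed tube, argon; then 1 M HCl, THF, rt
Reagents that add atoms: none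
Why: Proposed new method: the terminal CH2 of the diene (C6 of unit 2), which carries the largest HOMO coefficient, bonds first to the ethoxy-bearing alkyne carbon (C5), the acceptor end of the push–pull ynone, and the ketene-acetal carbon (C8a) closes onto the acyl-bearing carbon (C4a) in a concerted but strongly asynchronous [4+2] cycloaddition that gives 22. Ring A of unit 2 is thus closed intermolecularly as a six-membered carbocycle by two new sigma bonds across the s-cis diene, a conformation that the bulky substituents on the two inner diene carbons should favour. The orthoester-like carbon C8a of 22 then expels methanol together with a C6 hydrogen to give arene 23 and dilute acid removes both silyl groups, so the transient C8a stereocentre disappears and no stereocentre remains. The closest known reaction type is the cycloaddition of 1-alkoxy-1,3-bis(silyloxy)butadienes with acetylenic esters and ketones that aromatises to resorcinols; new here are the donor-substituted ynone and the di-ortho-substituted aryl group on C2 of the diene. The step needs only regioselectivity, which the matched polarisation of both partners secures, and the rival [3+3] cyclocondensation through C8 cannot aromatise because that carbon is already fully substituted. Heating below 80 °C without a Lewis acid spares the flavone carbonyl, the silyl ketene acetal and the ethoxyalkyne, which would lose ethylene at higher temperature.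

Step 14
Reactants: 24 6-(3-acetyl-4-ethoxy-2,6-dihydroxyphenyl)-5-(benzyloxy)-2-[4-(benzyloxy)phenyl]-7-methoxy-4H-chromen-4-one
Product: 25 6-[3-acetyl-6-(benzyloxy)-4-ethoxy-2-hydroxyphenyl]-5-(benzyloxy)-2-[4-(benzyloxy)phenyl]-7-methoxy-4H-chromen-4-one
Conditions: BnBr (1.05 equiv), K2CO3 (1.2 equiv), acetone, reflux
Reagents that add atoms: benzyl bromide, BrCc1ccccc1
Why: Chemoselective Williamson ether synthesis; the C8a hydroxyl of unit 2 is locked in a hydrogen bond to the acetyl group, so only the free C7 hydroxyl should react, which removes a deactivating para-phenoxide from the next step and costs no extra deprotection.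

Step 15
Reactants: 25 6-[3-acetyl-6-(benzyloxy)-4-ethoxy-2-hydroxyphenyl]-5-(benzyloxy)-2-[4-(benzyloxy)phenyl]-7-methoxy-4H-chromen-4-one; 2 4-(benzyloxy)benzaldehyde
Product: 26 5-(benzyloxy)-6-{6-(benzyloxy)-3-[(E)-3-(4-(benzyloxy)phenyl)prop-2-enoyl]-4-ethoxy-2-hydroxyphenyl}-2-[4-(benzyloxy)phenyl]-7-methoxy-4H-chromen-4-one
Conditions: 2 (1.5 equiv), KOH (50% aq.), EtOH/THF, rt; then 1 M HCl, 0 °C
Reagents that add atoms: none
Why: Claisen–Schmidt condensation as in step 1, now on a mono-phenolic ketone; at room temperature the 5-O-alkylated pyrone of unit 1 should withstand hydroxide (and could only reclose the same way if opened), and the E geometry again results from the elimination.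

Step 16
Reactants: 26 5-(benzyloxy)-6-{6-(benzyloxy)-3-[(E)-3-(4-(benzyloxy)phenyl)prop-2-enoyl]-4-ethoxy-2-hydroxyphenyl}-2-[4-(benzyloxy)phenyl]-7-methoxy-4H-chromen-4-one
Product: 27 7-(benzyloxy)-8-{5-(benzyloxy)-2-[4-(benzyloxy)phenyl]-7-methoxy-4-oxo-4H-chromen-6-yl}-2-[4-(benzyloxy)phenyl]-5-ethoxy-4H-chromen-4-one
Conditions: I2 (10 mol%), DMSO, 125 °C
Reagents that add atoms: none
Why: Iodine-catalysed oxidative cyclisation as in step 2; the C8a hydroxyl is the only phenol of 26, since C5 carries ethoxy and C7 benzyloxy, so the new pyrone can form only in the 8-aryl sense.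

Step 17
Reactants: 27 7-(benzyloxy)-8-{5-(benzyloxy)-2-[4-(benzyloxy)phenyl]-7-methoxy-4-oxo-4H-chromen-6-yl}-2-[4-(benzyloxy)phenyl]-5-ethoxy-4H-chromen-4-one
Product: 28 8-[5-hydroxy-2-(4-hydroxyphenyl)-7-methoxy-4-oxo-4H-chromen-6-yl]-5,7-dihydroxy-2-(4-hydroxyphenyl)-4H-chromen-4-one
Conditions: BCl3 (12 equiv), C6HMe5 (12 equiv), CH2Cl2, −78 °C → rt; then MeOH/H2O
Reagents that add atoms: none
Why: Lewis-acid ether cleavage; BCl3 removes the four benzyl ethers in the cold while pentamethylbenzene traps the benzyl cations, and on warming the boron chelate between the C4 carbonyl and O5 of unit 2 activates only the peri ethyl ether for chloride attack, whereas the unchelated 7-methoxy group of unit 1 is inert to BCl3.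

Compound list
1 | 1-(2,6-dihydroxy-4-methoxyphenyl)ethanone | COc1cc(O)c(C(C)=O)c(O)c1 | starting material
2 | 4-(benzyloxy)benzaldehyde | O=Cc1ccc(OCc2ccccc2)cc1 | starting material
3 | (E)-3-[4-(benzyloxy)phenyl]-1-(2,6-dihydroxy-4-methoxyphenyl)prop-2-en-1-one | COc1cc(O)c(C(=O)/C=C/c2ccc(OCc3ccccc3)cc2)c(O)c1 | intermediate
4 | 2-[4-(benzyloxy)phenyl]-5-hydroxy-7-methoxy-4H-chromen-4-one | COc1cc(O)c2c(=O)cc(-c3ccc(OCc4ccccc4)cc3)oc2c1 | intermediate
5 | allyl bromide | C=CCBr | starting material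
6 | 5-(allyloxy)-2-[4-(benzyloxy)phenyl]-7-methoxy-4H-chromen-4-one | C=CCOc1cc(OC)cc2oc(-c3ccc(OCc4ccccc4)cc3)cc(=O)c12 | intermediate
7 | 6-allyl-2-[4-(benzyloxy)phenyl]-5-hydroxy-7-methoxy-4H-chromen-4-one | C=CCc1c(OC)cc2oc(-c3ccc(OCc4ccccc4)cc3)cc(=O)c2c1O | intermediate
8 | 6-allyl-5-(benzyloxy)-2-[4-(benzyloxy)phenyl]-7-methoxy-4H-chromen-4-one | C=CCc1c(OC)cc2oc(-c3ccc(OCc4ccccc4)cc3)cc(=O)c2c1OCc1ccccc1 | intermediate
9 | 5-(benzyloxy)-2-[4-(benzyloxy)phenyl]-6-(2,3-dihydroxypropyl)-7-methoxy-4H-chromen-4-one (racemic, not isolated) | OCC(O)Cc1c(OC)cc2oc(-c3ccc(OCc4ccccc4)cc3)cc(=O)c2c1OCc1ccccc1 | intermediate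
10 | 2-{5-(benzyloxy)-2-[4-(benzyloxy)phenyl]-7-methoxy-4-oxo-4H-chromen-6-yl}acetaldehyde | O=CCc1c(OC)cc2oc(-c3ccc(OCc4ccccc4)cc3)cc(=O)c2c1OCc1ccccc1 | intermediate
11 | 2-{5-(benzyloxy)-2-[4-(benzyloxy)phenyl]-7-methoxy-4-oxo-4H-chromen-6-yl}acetic acid | OC(=O)Cc1c(OC)cc2oc(-c3ccc(OCc4ccccc4)cc3)cc(=O)c2c1OCc1ccccc1 | intermediate
12 | methyl 2-{5-(benzyloxy)-2-[4-(benzyloxy)phenyl]-7-methoxy-4-oxo-4H-chromen-6-yl}acetate | COC(=O)Cc1c(OC)cc2oc(-c3ccc(OCc4ccccc4)cc3)cc(=O)c2c1OCc1ccccc1 | intermediate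
13 | lithium enolate of ester 12 (geometry irrelevant, not isolated) | [Li+].COC([O-])=Cc1c(OC)cc2oc(-c3ccc(OCc4ccccc4)cc3)cc(=O)c2c1OCc1ccccc1 | intermediate
14 | methyl 2-{5-(benzyloxy)-2-[4-(benzyloxy)phenyl]-7-methoxy-4-oxo-4H-chromen-6-yl}-3-oxobutanoate (racemic, labile centre, in equilibrium with its enol) | COC(=O)C(C(C)=O)c1c(OC)cc2oc(-c3ccc(OCc4ccccc4)cc3)cc(=O)c2c1OCc1ccccc1 | intermediate
15 | methyl (Z)-2-{5-(benzyloxy)-2-[4-(benzyloxy)phenyl]-7-methoxy-4-oxo-4H-chromen-6-yl}-3-(trimethylsilyloxy)but-2-enoate | COc1cc2oc(-c3ccc(OCc4ccccc4)cc3)cc(=O)c2c(OCc2ccccc2)c1/C(C(=O)OC)=C(\C)O[Si](C)(C)C | intermediate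
16 | lithium dienolate of 15 (geometry irrelevant, not isolated) | [Li+].COC([O-])=C(C(=C)O[Si](C)(C)C)c1c(OC)cc2oc(-c3ccc(OCc4ccccc4)cc3)cc(=O)c2c1OCc1ccccc1 | intermediate
17 | 5-(benzyloxy)-2-[4-(benzyloxy)phenyl]-7-methoxy-6-[(1E)-1-methoxy-1,3-bis(trimethylsilyloxy)buta-1,3-dien-2-yl]-4H-chromen-4-one (drawn as one ketene-acetal isomer) | COc1cc2oc(-c3ccc(OCc4ccccc4)cc3)cc(=O)c2c(OCc2ccccc2)c1/C(C(=C)O[Si](C)(C)C)=C(/OC)O[Si](C)(C)C | intermediate
18 | ethoxyacetylene | C#COCC | starting material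
19 | lithium ethoxyacetylide (not isolated) | [Li+].[C-]#COCC | intermediate
20 | lithium 4-ethoxy-2-[methoxy(methyl)amino]but-3-yn-2-olate (racemic, not isolated) | [Li+].CCOC#CC(C)([O-])N(C)OC | intermediate
21 | 4-ethoxybut-3-yn-2-one | CCOC#CC(C)=O | intermediate
22 | cycloadduct: 6-[3-acetyl-4-ethoxy-2-methoxy-2,6-bis(trimethylsilyloxy)cyclohexa-3,6-dien-1-yl] derivative of the unit 1 flavone (racemic, not isolated) | CCOC1=C(C(C)=O)C(OC)(O[Si](C)(C)C)C(c2c(OC)cc3oc(-c4ccc(OCc5ccccc5)cc4)cc(=O)c3c2OCc2ccccc2)=C(O[Si](C)(C)C)C1 | intermediate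
23 | 6-[3-acetyl-4-ethoxy-2,6-bis(trimethylsilyloxy)phenyl]-5-(benzyloxy)-2-[4-(benzyloxy)phenyl]-7-methoxy-4H-chromen-4-one (not isolated) | CCOc1cc(O[Si](C)(C)C)c(-c2c(OC)cc3oc(-c4ccc(OCc5ccccc5)cc4)cc(=O)c3c2OCc2ccccc2)c(O[Si](C)(C)C)c1C(C)=O | intermediate
24 | 6-(3-acetyl-4-ethoxy-2,6-dihydroxyphenyl)-5-(benzyloxy)-2-[4-(benzyloxy)phenyl]-7-methoxy-4H-chromen-4-one | COc1cc2oc(-c3ccc(OCc4ccccc4)cc3)cc(=O)c2c(OCc2ccccc2)c1-c1c(O)cc(OCC)c(C(C)=O)c1O | intermediate
25 | 6-[3-acetyl-6-(benzyloxy)-4-ethoxy-2-hydroxyphenyl]-5-(benzyloxy)-2-[4-(benzyloxy)phenyl]-7-methoxy-4H-chromen-4-one | COc1cc2oc(-c3ccc(OCc4ccccc4)cc3)cc(=O)c2c(OCc2ccccc2)c1-c1c(OCc2ccccc2)cc(OCC)c(C(C)=O)c1O | intermediate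
26 | 5-(benzyloxy)-6-{6-(benzyloxy)-3-[(E)-3-(4-(benzyloxy)phenyl)prop-2-enoyl]-4-ethoxy-2-hydroxyphenyl}-2-[4-(benzyloxy)phenyl]-7-methoxy-4H-chromen-4-one | COc1cc2oc(-c3ccc(OCc4ccccc4)cc3)cc(=O)c2c(OCc2ccccc2)c1-c1c(OCc2ccccc2)cc(OCC)c(C(=O)/C=C/c2ccc(OCc3ccccc3)cc2)c1O | intermediate
27 | 7-(benzyloxy)-8-{5-(benzyloxy)-2-[4-(benzyloxy)phenyl]-7-methoxy-4-oxo-4H-chromen-6-yl}-2-[4-(benzyloxy)phenyl]-5-ethoxy-4H-chromen-4-one | COc1cc2oc(-c3ccc(OCc4ccccc4)cc3)cc(=O)c2c(OCc2ccccc2)c1-c1c(OCc2ccccc2)cc(OCC)c2c(=O)cc(-c3ccc(OCc4ccccc4)cc3)oc12 | intermediate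
28 | 8-[5-hydroxy-2-(4-hydroxyphenyl)-7-methoxy-4-oxo-4H-chromen-6-yl]-5,7-dihydroxy-2-(4-hydroxyphenyl)-4H-chromen-4-one (CNP0246647.0, the 7-methyl ether of 6,8-linked biapigenin) | COc1cc2oc(-c3ccc(O)cc3)cc(=O)c2c(O)c1-c1c(O)cc(O)c2c(=O)cc(-c3ccc(O)cc3)oc12 | target

Total step count: 17. Longest linear sequence: 16 (steps 1–11 and 13–17); step 12 is a one-step side branch.

Steps most likely to fail

Step 13 (the labelled step). The cycloaddition may stall. The twisted aryl group screens both faces of the diene next to C8a and the ethoxy donor tempers the alkyne, so protodesilylation of the diene or thermal decay of the ynone could win.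

- The fallback uses known chemistry, a Suzuki–Miyaura union of two complete flavones, and sets out from 4.
- Benzyltrimethylammonium dichloroiodate (BnMe3N·ICl2) and CaCO3 in CH2Cl2/MeOH should iodinate 4 ortho to the free 5-OH to give 2-[4-(benzyloxy)phenyl]-5-hydroxy-6-iodo-7-methoxy-4H-chromen-4-one F1. Benzylation (BnBr, K2CO3, DMF) then gives the 5-O-benzyl 6-iodide F2.
- Commercial apigenin is perbenzylated to tri-O-benzylapigenin F3. Iodination (I2, CF3CO2Ag, CH2Cl2) at C8, the site that 5,7-dialkoxyflavones offer to electrophiles, gives the 8-iodide F4.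
- Miyaura borylation (B2pin2, PdCl2(dppf), KOAc, dioxane, 90 °C) converts it into the 8-pinacolboronate F5.
- Coupling of F2 with F5 (Pd2(dba)3, SPhos, K3PO4, toluene/H2O, 100 °C) should give the penta-O-benzyl biflavone F6. The conditions of step 17 bring it back to the route at 28.

Step 11. Competing metalation of the pyrone at C3, C-silylation, or hydrolysis of the ketene acetal during handling may erode the quality of a diene that cannot be purified.

- The fallback is a double soft enolisation that uses no lithium amide, and it sets out from 14.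
- With t-BuMe2SiOTf (3 equiv) and Et3N in CH2Cl2 at 0 °C to rt, 14 should give the bis(tert-butyldimethylsilyl) diene F7.
- This diene should survive a cold NaHCO3 wash, which also frees the pyrone carbonyl from any silyl triflate adduct, and a quick pass through Et3N-deactivated silica.
- Cycloaddition with 21 as in step 13 then passes through the silylated cyclohexadiene F8 and the bis(silyl) arene F9. HF·pyridine in THF returns to the route at 24.

Step 12. Conjugate addition of the released amine, hydration of the ynol ether during the quench, or evaporative loss of the small product may spoil the ynone.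

- The fallback replaces acylation by addition and oxidation, and sets out from 18.
- Lithium acetylide 19 is added to acetaldehyde (THF, −78 °C, neutral work-up) to give racemic 4-ethoxybut-3-yn-2-ol F10.
- Activated MnO2 in CH2Cl2 at rt, followed by filtration and careful concentration, comes back to the route at 21. No amine and no aqueous acid then meets the ynone.

Further compounds
F1 | step 13 | 2-[4-(benzyloxy)phenyl]-5-hydroxy-6-iodo-7-methoxy-4H-chromen-4-one | COc1cc2oc(-c3ccc(OCc4ccccc4)cc3)cc(=O)c2c(O)c1I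
F2 | step 13 | 5-(benzyloxy)-2-[4-(benzyloxy)phenyl]-6-iodo-7-methoxy-4H-chromen-4-one | COc1cc2oc(-c3ccc(OCc4ccccc4)cc3)cc(=O)c2c(OCc2ccccc2)c1I
F3 | step 13 | 5,7-bis(benzyloxy)-2-[4-(benzyloxy)phenyl]-4H-chromen-4-one | O=c1cc(-c2ccc(OCc3ccccc3)cc2)oc2cc(OCc3ccccc3)cc(OCc3ccccc3)c12
F4 | step 13 | 5,7-bis(benzyloxy)-2-[4-(benzyloxy)phenyl]-8-iodo-4H-chromen-4-one | O=c1cc(-c2ccc(OCc3ccccc3)cc2)oc2c(I)c(OCc3ccccc3)cc(OCc3ccccc3)c12
F5 | step 13 | 5,7-bis(benzyloxy)-2-[4-(benzyloxy)phenyl]-8-(4,4,5,5-tetramethyl-1,3,2-dioxaborolan-2-yl)-4H-chromen-4-one | CC1(C)OB(OC1(C)C)c1c(OCc2ccccc2)cc(OCc2ccccc2)c2c(=O)cc(-c3ccc(OCc4ccccc4)cc3)oc12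
F6 | step 13 | 5,7-bis(benzyloxy)-8-{5-(benzyloxy)-2-[4-(benzyloxy)phenyl]-7-methoxy-4-oxo-4H-chromen-6-yl}-2-[4-(benzyloxy)phenyl]-4H-chromen-4-one | COc1cc2oc(-c3ccc(OCc4ccccc4)cc3)cc(=O)c2c(OCc2ccccc2)c1-c1c(OCc2ccccc2)cc(OCc2ccccc2)c2c(=O)cc(-c3ccc(OCc4ccccc4)cc3)oc12
F7 | step 11 | 5-(benzyloxy)-2-[4-(benzyloxy)phenyl]-6-[(1E)-1,3-bis(tert-butyldimethylsilyloxy)-1-methoxybuta-1,3-dien-2-yl]-7-methoxy-4H-chromen-4-one | COc1cc2oc(-c3ccc(OCc4ccccc4)cc3)cc(=O)c2c(OCc2ccccc2)c1/C(C(=C)O[Si](C)(C)C(C)(C)C)=C(/OC)O[Si](C)(C)C(C)(C)C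
F8 | step 11 | bis(tert-butyldimethylsilyl) analogue of cycloadduct 22 (racemic) | CCOC1=C(C(C)=O)C(OC)(O[Si](C)(C)C(C)(C)C)C(c2c(OC)cc3oc(-c4ccc(OCc5ccccc5)cc4)cc(=O)c3c2OCc2ccccc2)=C(O[Si](C)(C)C(C)(C)C)C1
F9 | step 11 | 6-[3-acetyl-2,6-bis(tert-butyldimethylsilyloxy)-4-ethoxyphenyl]-5-(benzyloxy)-2-[4-(benzyloxy)phenyl]-7-methoxy-4H-chromen-4-one | CCOc1cc(O[Si](C)(C)C(C)(C)C)c(-c2c(OC)cc3oc(-c4ccc(OCc5ccccc5)cc4)cc(=O)c3c2OCc2ccccc2)c(O[Si](C)(C)C(C)(C)C)c1C(C)=O
F10 | step 12 | 4-ethoxybut-3-yn-2-ol (racemic) | CCOC#CC(C)O
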